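**Retrosynthetic overview** (labdane numbering: decalin C1–C10, C3 carbinol, C4 gem-dimethyl, ring B alkene C7=C8, side chain C11–C16)
1. The axial C3 alcohol is made last, from the C3 ketone with a bulky hydride.
2. Key disconnection: both rings come from one acyclic α-keto xanthate in a single radical cascade. Ring A closes first through the C1–C2 bond (C2 α-keto radical onto the C10 isopropenyl group). Ring B closes second through C9–C10 (tertiary C10 radical onto an allylic sulfone, which leaves as a sulfonyl radical and fixes the C7=C8 alkene).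
3. Enabling feature: in ring A the C3 carbonyl is blocked on one side by quaternary C4, so C2 is its only α-carbon and lies five atoms from C1 of a C10(CH3)=C1H2 unit. In ring B the C7=C8 alkene is allylic to C9, exactly where an allyl sulfone spanning C7–C8–C9 leaves it.
4. The cascade precursor comes from sulfone alkylation (C6–C7). One partner is an (S)-citronellol-derived allyl ethyl sulfone that already carries C13 and the (R)-2-methylbutanoate. The other is a C1–C6 iodide holding C5, the only stereocentre that steers the ring closures, set by Rh-catalysed asymmetric conjugate addition.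
5. The sulfone carbon C7 is used as a mixture of epimers and becomes sp2, so the key step is stereoconvergent.

Key step: step 14

Remark: the SMILES is read as the normal-series labdane with 5α-H, 9α-H, 10β-CH3, an axial 3α-OH, 13S and an (R)-2-methylbutanoate; (R)-2-methylbutanoic acid and (S)-citronellol are taken as purchasable single enantiomers.

**Route**

Step 1
Reactants: 1 (S)-citronellol; 2 (2R)-2-methylbutanoic acid
Product: 3 (3S)-3,7-dimethyloct-6-en-1-yl (2R)-2-methylbutanoate
Conditions: DCC, DMAP (5 mol %), CH2Cl2, 0 °C → rt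
Reagents that add atoms: none
Why: Steglich esterification of a primary alcohol, in which no stereocentre is formed and the α-centre of the acid should not epimerise under carbodiimide activation at low DMAP loading.

Step 2
Reactants: 3 (3S)-3,7-dimethyloct-6-en-1-yl (2R)-2-methylbutanoate
Product: 4 (3S,6E)-8-hydroxy-3,7-dimethyloct-6-en-1-yl (2R)-2-methylbutanoate
Conditions: SeO2 (0.3 equiv), t-BuOOH (3 equiv), salicylic acid (10 mol %), CH2Cl2, 0 °C → rt
Reagents that add atoms: tert-butyl hydroperoxide, CC(C)(C)OO
Why: SeO2-catalysed allylic oxidation (ene reaction then [2,3]-shift) of the terminal gem-dimethyl alkene should oxidise only the E-methyl group and so fix the E geometry of the future C8=C9 alkene, the run being stopped before the enal builds up.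

Step 3
Reactants: 4 (3S,6E)-8-hydroxy-3,7-dimethyloct-6-en-1-yl (2R)-2-methylbutanoate
Product: 5 (3S,6E)-8-bromo-3,7-dimethyloct-6-en-1-yl (2R)-2-methylbutanoate
Conditions: CBr4, PPh3, CH2Cl2, 0 °C
Reagents that add atoms: carbon tetrabromide, BrC(Br)(Br)Br
Why: Appel bromination by SN2 at the primary allylic carbon should keep the alkene geometry.

Step 4
Reactants: 5 (3S,6E)-8-bromo-3,7-dimethyloct-6-en-1-yl (2R)-2-methylbutanoate
Product: 6 (3S,6E)-8-(ethanesulfonyl)-3,7-dimethyloct-6-en-1-yl (2R)-2-methylbutanoate
Conditions: EtSO2Na, DMF, rt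
Reagents that add atoms: sodium ethanesulfinate, CCS(=O)[O-].[Na+]
Why: S-alkylation of the sulfinate by SN2 at the soft allylic bromide should give the allyl ethyl sulfone without touching the alkene geometry.

Step 5
Reactants: 7 (tert-butyldimethylsilyloxy)acetaldehyde
Product: 8 ethyl (2E)-4-[(tert-butyldimethylsilyl)oxy]but-2-enoate
Conditions: Ph3P=CHCO2Et, CH2Cl2, rt
Reagents that add atoms: ethyl (triphenylphosphoranylidene)acetate, CCOC(=O)C=P(c1ccccc1)(c1ccccc1)c1ccccc1
Why: Wittig olefination with a stabilised ylide should give the E-enoate.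

Step 6
Reactants: 8 ethyl (2E)-4-[(tert-butyldimethylsilyl)oxy]but-2-enoate
Product: 9 ethyl (3S)-3-{[(tert-butyldimethylsilyl)oxy]methyl}-4-methylpent-4-enoate
Conditions: [Rh(cod)Cl]2 (2.5 mol %), (R)-BINAP (6 mol %), isopropenyl-B(pin) (2 equiv), aq KOH (0.5 equiv), 1,4-dioxane, 60 °C
Reagents that add atoms: isopropenylboronic acid pinacol ester, CC(=C)B1OC(C)(C)C(C)(C)O1
Why: Hayashi–Miyaura asymmetric 1,4-addition of the alkenyl group, in which the (R)-BINAP–rhodium catalyst is expected by its established facial model to add to the α-re face of the E-enoate and so set the (S) centre that becomes C5.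

Step 7
Reactants: 9 ethyl (3S)-3-{[(tert-butyldimethylsilyl)oxy]methyl}-4-methylpent-4-enoate
Product: 11 ethyl (3R)-3-{[(tert-butyldimethylsilyl)oxy]methyl}-2,2,4-trimethylpent-4-enoate, via monomethylated ester 10 (not isolated)
Conditions: LiN(i-Pr)2, THF, −78 °C, then MeI; recool, LiN(i-Pr)2, DMPU, then MeI, −78 °C → rt
Reagents that add atoms: iodomethane, CI
Why: Two successive ester enolate methylations build the quaternary C4, which carries two identical methyl groups and so is not stereogenic, while the β-stereocentre is not enolisable and is kept (its descriptor changes only through priorities).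

Step 8
Reactants: 11 ethyl (3R)-3-{[(tert-butyldimethylsilyl)oxy]methyl}-2,2,4-trimethylpent-4-enoate
Product: 12 tert-butyl{[(2R)-4-ethoxy-3,3-dimethyl-2-(prop-1-en-2-yl)pent-4-en-1-yl]oxy}dimethylsilane
Conditions: Cp2TiMe2 (2.5 equiv), toluene, 70 °C, dark; basic alumina
Reagents that add atoms: dimethyltitanocene, C[Ti](C)(C1C=CC=C1)C1C=CC=C1
Why: Petasis methylenation turns the ester carbonyl into an ethyl enol ether under non-basic conditions, which masks the future C3 ketone and marks C2 for later halogenation.

Step 9
Reactants: 12 tert-butyl{[(2R)-4-ethoxy-3,3-dimethyl-2-(prop-1-en-2-yl)pent-4-en-1-yl]oxy}dimethylsilane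
Product: 13 (2R)-4-ethoxy-3,3-dimethyl-2-(prop-1-en-2-yl)pent-4-en-1-ol
Conditions: Bu4NF, THF, 0 °C; Et3N-buffered work-up
Reagents that add atoms: none
Why: Fluoride desilylation in a basic medium should free the primary alcohol while the acid-labile enol ether survives.

Step 10
Reactants: 13 (2R)-4-ethoxy-3,3-dimethyl-2-(prop-1-en-2-yl)pent-4-en-1-ol
Product: 15 (4R)-2-ethoxy-4-(iodomethyl)-3,3,5-trimethylhexa-1,5-diene, via mesylate 14 (not isolated)
Conditions: MsCl, Et3N, CH2Cl2, −10 °C; then NaI, NaHCO3, acetone, 50 °C
Reagents that add atoms: methanesulfonyl chloride, CS(=O)(=O)Cl (in 14 only); sodium iodide, [Na+].[I-]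
Why: Mesylation and Finkelstein exchange (SN2 at the primary carbon) avoid free iodine and acid, both of which would attack the enol ether, and leave the adjacent stereocentre untouched.

Step 11
Reactants: 6 (3S,6E)-8-(ethanesulfonyl)-3,7-dimethyloct-6-en-1-yl (2R)-2-methylbutanoate; 15 (4R)-2-ethoxy-4-(iodomethyl)-3,3,5-trimethylhexa-1,5-diene
Product: 16 (3S,6E,8RS,10R)-12-ethoxy-8-(ethanesulfonyl)-3,7,11,11-tetramethyl-10-(prop-1-en-2-yl)trideca-6,12-dien-1-yl (2R)-2-methylbutanoate
Conditions: 6, LiN(i-Pr)2 (1.0 equiv), THF, −78 °C; DMPU, then 15, −78 → −20 °C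
Reagents that add atoms: none
Why: α-Alkylation of the lithiated allylic sulfone (Julia-type sulfone alkylation) by SN2 at the primary iodide joins C6 to C7, the new sulfone-bearing centre forming as both epimers, which is harmless because step 14 erases it, and one equivalent of amide base at low temperature should leave the hindered ester untouched.

Step 12
Reactants: 16 (3S,6E,8RS,10R)-12-ethoxy-8-(ethanesulfonyl)-3,7,11,11-tetramethyl-10-(prop-1-en-2-yl)trideca-6,12-dien-1-yl (2R)-2-methylbutanoate
Product: 17 (3S,6E,8RS,10R)-13-bromo-8-(ethanesulfonyl)-3,7,11,11-tetramethyl-12-oxo-10-(prop-1-en-2-yl)tridec-6-en-1-yl (2R)-2-methylbutanoate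
Conditions: NBS (1.0 equiv), NaHCO3, THF–H2O 4:1, −20 °C
Reagents that add atoms: N-bromosuccinimide, O=C1CCC(=O)N1Br; water, O
Why: Bromination of the enol ether in water gives the bromomethyl ketone regiospecifically, because the enol ether is far more nucleophilic than the isopropenyl group or the sulfone-deactivated alkene.

Step 13
Reactants: 17 (3S,6E,8RS,10R)-13-bromo-8-(ethanesulfonyl)-3,7,11,11-tetramethyl-12-oxo-10-(prop-1-en-2-yl)tridec-6-en-1-yl (2R)-2-methylbutanoate
Product: 18 (3S,6E,8RS,10R)-13-[(ethoxycarbonothioyl)sulfanyl]-8-(ethanesulfonyl)-3,7,11,11-tetramethyl-12-oxo-10-(prop-1-en-2-yl)tridec-6-en-1-yl (2R)-2-methylbutanoate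
Conditions: KSC(S)OEt, acetone, 0 °C
Reagents that add atoms: potassium O-ethyl carbonodithioate, CCOC(=S)[S-].[K+]
Why: SN2 displacement of the α-bromoketone by the xanthate salt is fast and should give the radical precursor without enolisation.

Step 14
Reactants: 18 (3S,6E,8RS,10R)-13-[(ethoxycarbonothioyl)sulfanyl]-8-(ethanesulfonyl)-3,7,11,11-tetramethyl-12-oxo-10-(prop-1-en-2-yl)tridec-6-en-1-yl (2R)-2-methylbutanoate
Product: 19 (13S)-3-oxolabd-7-en-15-yl (2R)-2-methylbutanoate (trans-decalin, 5α-H, 9α-H, 10β-CH3)
Conditions: dilauroyl peroxide (portions, 0.4 equiv in all), degassed PhCl, 110 °C, 0.01 M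
Reagents that add atoms: none
Why: Proposed new method: peroxide-derived alkyl radicals start a xanthate-transfer chain that gives the C2 α-keto radical, which closes ring A by attack on C1 of the isopropenyl group; the tertiary C10 radical then closes ring B by attack on C9 of the allylic sulfone, and the C8 radical expels EtSO2•, which loses SO2 to an ethyl radical that takes the xanthate group from the next molecule of 18. The closest known reaction types are xanthate-transfer cyclisation of α-keto radicals, stepwise 6-endo radical polyene cyclisation to trans-decalins, and tin-free radical allylation of xanthates with allyl ethyl sulfones by addition–fragmentation; new is their merger into one intramolecular cascade ended by a fragmentation that leaves the alkene inside the ring. Ring A closes 6-endo-trig rather than 5-exo because the carbonyl lies inside the forming ring and the internal alkene carbon carries a methyl group; ring B closes 6-endo-trig at the less substituted carbon of the trisubstituted alkene, which the allylic sulfonyl group also polarity-matches to the nucleophilic tertiary radical. The quaternary C10 centre is set by the C5 stereocentre through a chair transition state that keeps the C5–C4 bond equatorial and gives the trans ring fusion, and C9 is set by the E geometry of the C8=C9 alkene, which places the side chain equatorial. Both C7 epimers converge on one product because C7 becomes sp2, and the fragmentation fixes the alkene at C7=C8 with no regioisomer. The step needs cyclisation to outrun intermolecular addition and irreversible trapping of the intermediate radicals, which high dilution and the reversible, degenerate exchange of the xanthate group should secure.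

Step 15
Reactants: 19 (13S)-3-oxolabd-7-en-15-yl (2R)-2-methylbutanoate
Product: 20 (13S)-3α-hydroxylabd-7-en-15-yl (2R)-2-methylbutanoate
Conditions: LiBH(s-Bu)3, THF, −78 °C; then H2O
Reagents that add atoms: none
Why: The bulky trialkylborohydride should attack the 4,4-dimethyl-3-ketone from the equatorial direction and give the axial 3α-alcohol, as in reductions of 3-oxo-4,4-dimethyl triterpenoids, while the ester is not reduced at this temperature.

**Compound list**
1 | (S)-citronellol | OCC[C@@H](C)CCC=C(C)C | starting material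
2 | (2R)-2-methylbutanoic acid | CC[C@@H](C)C(=O)O | starting material
3 | (3S)-3,7-dimethyloct-6-en-1-yl (2R)-2-methylbutanoate | CC[C@@H](C)C(=O)OCC[C@@H](C)CCC=C(C)C | intermediate
4 | (3S,6E)-8-hydroxy-3,7-dimethyloct-6-en-1-yl (2R)-2-methylbutanoate | CC[C@@H](C)C(=O)OCC[C@@H](C)CC/C=C(\C)CO | intermediate
5 | (3S,6E)-8-bromo-3,7-dimethyloct-6-en-1-yl (2R)-2-methylbutanoate | CC[C@@H](C)C(=O)OCC[C@@H](C)CC/C=C(\C)CBr | intermediate
6 | (3S,6E)-8-(ethanesulfonyl)-3,7-dimethyloct-6-en-1-yl (2R)-2-methylbutanoate | CC[C@@H](C)C(=O)OCC[C@@H](C)CC/C=C(\C)CS(=O)(=O)CC | intermediate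
7 | (tert-butyldimethylsilyloxy)acetaldehyde | O=CCO[Si](C)(C)C(C)(C)C | starting material
8 | ethyl (2E)-4-[(tert-butyldimethylsilyl)oxy]but-2-enoate | CCOC(=O)/C=C/CO[Si](C)(C)C(C)(C)C | intermediate
9 | ethyl (3S)-3-{[(tert-butyldimethylsilyl)oxy]methyl}-4-methylpent-4-enoate | CCOC(=O)C[C@@H](C(C)=C)CO[Si](C)(C)C(C)(C)C | intermediate
10 | ethyl (3S)-3-{[(tert-butyldimethylsilyl)oxy]methyl}-2,4-dimethylpent-4-enoate (both C2 epimers) | CCOC(=O)C(C)[C@@H](C(C)=C)CO[Si](C)(C)C(C)(C)C | intermediate
11 | ethyl (3R)-3-{[(tert-butyldimethylsilyl)oxy]methyl}-2,2,4-trimethylpent-4-enoate | CCOC(=O)C(C)(C)[C@@H](C(C)=C)CO[Si](C)(C)C(C)(C)C | intermediate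
12 | tert-butyl{[(2R)-4-ethoxy-3,3-dimethyl-2-(prop-1-en-2-yl)pent-4-en-1-yl]oxy}dimethylsilane | CCOC(=C)C(C)(C)[C@@H](C(C)=C)CO[Si](C)(C)C(C)(C)C | intermediate
13 | (2R)-4-ethoxy-3,3-dimethyl-2-(prop-1-en-2-yl)pent-4-en-1-ol | CCOC(=C)C(C)(C)[C@@H](C(C)=C)CO | intermediate
14 | (2R)-4-ethoxy-3,3-dimethyl-2-(prop-1-en-2-yl)pent-4-en-1-yl methanesulfonate | CCOC(=C)C(C)(C)[C@@H](C(C)=C)COS(C)(=O)=O | intermediate
15 | (4R)-2-ethoxy-4-(iodomethyl)-3,3,5-trimethylhexa-1,5-diene | CCOC(=C)C(C)(C)[C@@H](C(C)=C)CI | intermediate
16 | (3S,6E,8RS,10R)-12-ethoxy-8-(ethanesulfonyl)-3,7,11,11-tetramethyl-10-(prop-1-en-2-yl)trideca-6,12-dien-1-yl (2R)-2-methylbutanoate (sulfone carbon unassigned, both epimers) | CC[C@@H](C)C(=O)OCC[C@@H](C)CC/C=C(\C)C(C[C@H](C(C)=C)C(C)(C)C(=C)OCC)S(=O)(=O)CC | intermediate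
17 | (3S,6E,8RS,10R)-13-bromo-8-(ethanesulfonyl)-3,7,11,11-tetramethyl-12-oxo-10-(prop-1-en-2-yl)tridec-6-en-1-yl (2R)-2-methylbutanoate | CC[C@@H](C)C(=O)OCC[C@@H](C)CC/C=C(\C)C(C[C@H](C(C)=C)C(C)(C)C(=O)CBr)S(=O)(=O)CC | intermediate
18 | (3S,6E,8RS,10R)-13-[(ethoxycarbonothioyl)sulfanyl]-8-(ethanesulfonyl)-3,7,11,11-tetramethyl-12-oxo-10-(prop-1-en-2-yl)tridec-6-en-1-yl (2R)-2-methylbutanoate | CC[C@@H](C)C(=O)OCC[C@@H](C)CC/C=C(\C)C(C[C@H](C(C)=C)C(C)(C)C(=O)CSC(=S)OCC)S(=O)(=O)CC | intermediate
19 | (13S)-3-oxolabd-7-en-15-yl (2R)-2-methylbutanoate | CC[C@@H](C)C(=O)OCC[C@@H](C)CC[C@H]1C(C)=CC[C@H]2C(C)(C)C(=O)CC[C@]12C | intermediate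
20 | (13S)-3α-hydroxylabd-7-en-15-yl (2R)-2-methylbutanoate | CC[C@@H](C)C(=O)OCC[C@@H](C)CC[C@H]1C(C)=CC[C@H]2C(C)(C)[C@H](O)CC[C@]12C | target

**Step count and risks**
Total steps: 15. Longest linear sequence: 11 steps (from 7 through steps 5–15 to 20).

Steps most likely to fail:

1. Step 14 (proposed new method). The chain may stall after the first ring closure, with the tertiary radical lost to elimination or irreversible group transfer. The sulfonyl group may migrate along the allyl unit by a radical-chain 1,3-shift before SO2 is lost. The second closure may be poorly selective for the trans ring fusion. Fallback with known chemistry: the cascade is run as a reductive tin hydride chain from bromoketone 17, without the xanthate (Bu3SnH by syringe pump, AIBN, benzene, 80 °C, high dilution). This is the classical carrier for 6-endo radical polycyclisations from halides and for cyclisations ended by loss of a sulfonyl radical, which the stannane then reduces. It forms the same C1–C2 and C9–C10 bonds and comes back to the route at 19.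

2. Step 11. Substitution at the β-branched iodide may be slow, so that attack of the sulfonyl carbanion on the ester of a second molecule or proton transfer takes over. Fallback: the acyl group is taken off before the coupling and put back after it. Sulfone 6 is transesterified (K2CO3, MeOH) to (3S,6E)-8-(ethanesulfonyl)-3,7-dimethyloct-6-en-1-ol F1. Its alkoxide–sulfonyl dianion (n-BuLi, 2.1 equiv, THF–HMPA), which can be warmed to rt without risk, is alkylated with 15 to give the coupled alcohol (3S,6E,8RS,10R)-12-ethoxy-8-(ethanesulfonyl)-3,7,11,11-tetramethyl-10-(prop-1-en-2-yl)trideca-6,12-dien-1-ol F2. Steglich esterification of F2 with acid 2 (DCC, DMAP) comes back to the route at 16.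

3. Step 6. Transmetalation of the α-branched alkenylboronate may be sluggish, or facial selectivity on the acyclic silyloxy enoate may be poor, which would erode the only stereocentre that controls ring formation. Fallback: auxiliary control replaces catalyst control. Ester 8 is saponified (LiOH, THF–H2O) to (2E)-4-[(tert-butyldimethylsilyl)oxy]but-2-enoic acid F3. This is coupled through its pivaloyl mixed anhydride with lithiated (R)-4-phenyloxazolidin-2-one to the imide (4R)-3-{(2E)-4-[(tert-butyldimethylsilyl)oxy]but-2-enoyl}-4-phenyloxazolidin-2-one F4. Chelate-controlled addition of isopropenylmagnesium bromide with CuBr·SMe2, anti to the phenyl group, should give (4R)-3-[(3S)-3-{[(tert-butyldimethylsilyl)oxy]methyl}-4-methylpent-4-enoyl]-4-phenyloxazolidin-2-one F5. Ethanolysis (EtMgBr, EtOH, 0 °C) removes the auxiliary and comes back to the route at 9.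

**Further compounds**
F0 | step 14 | none | none
F1 | step 11 | (3S,6E)-8-(ethanesulfonyl)-3,7-dimethyloct-6-en-1-ol | OCC[C@@H](C)CC/C=C(\C)CS(=O)(=O)CC
F2 | step 11 | (3S,6E,8RS,10R)-12-ethoxy-8-(ethanesulfonyl)-3,7,11,11-tetramethyl-10-(prop-1-en-2-yl)trideca-6,12-dien-1-ol | OCC[C@@H](C)CC/C=C(\C)C(C[C@H](C(C)=C)C(C)(C)C(=C)OCC)S(=O)(=O)CC
F3 | step 6 | (2E)-4-[(tert-butyldimethylsilyl)oxy]but-2-enoic acid | CC(C)(C)[Si](C)(C)OC/C=C/C(=O)O
F4 | step 6 | (4R)-3-{(2E)-4-[(tert-butyldimethylsilyl)oxy]but-2-enoyl}-4-phenyloxazolidin-2-one | CC(C)(C)[Si](C)(C)OC/C=C/C(=O)N1[C@H](c2ccccc2)COC1=O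
F5 | step 6 | (4R)-3-[(3S)-3-{[(tert-butyldimethylsilyl)oxy]methyl}-4-methylpent-4-enoyl]-4-phenyloxazolidin-2-one | CC(C)(C)[Si](C)(C)OC[C@H](C(C)=C)CC(=O)N1[C@H](c2ccccc2)COC1=O
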